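## Retrosynthetic overview
1. The target is 8-hydroxylariciresinol-type. Remove the two phenol benzyl ethers and the silyl group. The C4 tertiary carbinol with its CH2Ar arm comes from an aryl-Grignard/Cu opening of a spiro-epoxide, which comes from a 4-methylene-THF made by Petasis olefination of the THF-4-one.
2. Epoxidation of the exocyclic alkene occurs anti to the C3 side chain. This puts the oxygen cis to the C2 aryl and the new CH2 cis to the C3 CH2OR, as the target requires.
3. Key step: the THF ring is formed in a single step, the only ring formation in the route. A chiral dirhodium catalyst promotes enantioselective intramolecular insertion of an α-diazo-β-ketoester carbenoid into the benzylic C–H of an aryl-CH2–O–CH2 ether. This sets C2 enantioselectively and C3 trans to it.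
4. The diazo ketoester comes from an alkoxide plus ethyl 4-chloroacetoacetate, followed by diazo transfer. The alkoxide derives from O-benzylvanillin.

Assumptions:
- Phenols are carried as benzyl ethers and removed in the last step.
- Rh2(S-PTTL)4 is assumed to give the (2R) enantiomer. This must be checked by ee and optical rotation, and the (R)-catalyst used if the sense is reversed.

## Route

**Step 1**
Reactants: 1 (4-bromo-2-methoxyphenol)
Product: 2 (1-benzyloxy-4-bromo-2-methoxybenzene)
Conditions: BnBr, K2CO3, DMF, 60 °C
Reagents that add atoms: benzyl bromide, BrCc1ccccc1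
Why: Williamson O-benzylation protects the phenol and gives the aryl bromide for the later Grignard reagent.

**Step 2**
Reactants: 3 (4-benzyloxy-3-methoxybenzaldehyde)
Product: 4 ((4-benzyloxy-3-methoxyphenyl)methanol)
Conditions: NaBH4, MeOH/THF, 0 °C
Reagents that add atoms: none
Why: Chemoselective aldehyde reduction; the benzyl ether is untouched.

**Step 3**
Reactants: 4 and 5 (ethyl 4-chloro-3-oxobutanoate)
Product: 6 (ethyl 4-[(4-benzyloxy-3-methoxybenzyl)oxy]-3-oxobutanoate)
Conditions: NaH (2.2 equiv), THF, 0 °C → rt
Reagents that add atoms: none (5 is a reactant)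
Why: Williamson displacement of the α-chloroketone by the sodium alkoxide, with the ketoester enolised as its sodium salt, gives the 4-alkoxyacetoacetate.

**Step 4**
Reactants: 6
Product: 7 (ethyl 2-diazo-4-[(4-benzyloxy-3-methoxybenzyl)oxy]-3-oxobutanoate)
Conditions: p-ABSA, Et3N, MeCN, 0 °C → rt
Reagents that add atoms: p-acetamidobenzenesulfonyl azide, CC(=O)Nc1ccc(cc1)S(=O)(=O)N=[N+]=[N-] (delivers N2)
Why: Regitz diazo transfer to the acidic methylene gives the acceptor/acceptor diazo compound.

**Step 5 (key step)**
Reactants: 7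
Product: 8 (ethyl (2R,3S)-2-[4-benzyloxy-3-methoxyphenyl]-4-oxotetrahydrofuran-3-carboxylate, 2,3-trans)
Conditions: Rh2(S-PTTL)4 (1 mol %), CH2Cl2, 23 °C (trans-selectivity can be improved by brief Et3N equilibration)
Reagents that add atoms: none (N2 is lost)
Why: Chiral Rh(II)-carbenoid intramolecular C–H insertion into the electron-rich benzylic ether C–H closes the THF ring. The catalyst controls the face of the benzylic carbon, setting C2. C3 sits between the ketone and the ester and is epimerisable, so it settles trans to the aryl group. Competing Buchner-type arene addition is suppressed by the bulky catalyst.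

**Step 6**
Reactants: 8
Product: 9 ([(2R,3R)-2-aryl-4-hydroxy-THF-3-yl]methanol, C4 epimeric mixture; aryl = 4-benzyloxy-3-methoxyphenyl)
Conditions: LiAlH4 (2 equiv), THF, 0 °C
Reagents that add atoms: none
Why: Ester and ketone are both reduced. The new C4 carbinol stereocentre is destroyed again in Step 8. C3 is no longer acidic, so the trans relationship is locked.

**Step 7**
Reactants: 9
Product: 10 (primary TBDPS ether, secondary C4-OH free)
Conditions: TBDPSCl, imidazole, DMF/CH2Cl2, 0 °C
Reagents that add atoms: tert-butyldiphenylsilyl chloride, CC(C)(C)[Si](Cl)(c1ccccc1)c1ccccc1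
Why: Silylation is selective for the primary alcohol over the hindered ring secondary alcohol. The bulky silyl group also blocks the top face for Step 10.

**Step 8**
Reactants: 10
Product: 11 ((2R,3S)-2-aryl-3-[(TBDPSO)methyl]tetrahydrofuran-4-one)
Conditions: Dess–Martin periodinane, NaHCO3, CH2Cl2, 0 °C
Reagents that add atoms: none
Why: Mild, non-basic oxidation avoids E1cB loss of silanol and epimerisation at C3, which a Swern oxidation would risk.

**Step 9**
Reactants: 11
Product: 12 (4-methylene-THF, (2R,3S))
Conditions: Cp2TiMe2, toluene/THF, 65 °C, dark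
Reagents that add atoms: dimethyltitanocene, C[Ti](C)(C1C=CC=C1)C1C=CC=C1 (delivers =CH2 via Cp2Ti=CH2)
Why: Petasis methylenation is non-basic, so the enolisable, β-silyloxy ketone does not epimerise or eliminate.

**Step 10**
Reactants: 12
Product: 13 (spiro-epoxide, (3S,6R,7S)-6-aryl-7-[(TBDPSO)methyl]-1,5-dioxaspiro[2.4]heptane)
Conditions: DMDO, acetone/CH2Cl2, 0 °C
Reagents that add atoms: dimethyldioxirane, CC1(C)OO1 (delivers O)
Why: Substrate-controlled epoxidation of the exocyclic alkene. DMDO approaches anti to the adjacent bulky C3 CH2OTBDPS arm, so the epoxide O ends up on the face of the C2 aryl and the epoxide CH2 on the face of the C3 side chain. This is the C4 relative configuration of the target. The minor diastereomer is removed by chromatography.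

**Step 11**
Reactants: 13 and 2 (converted in situ to ArMgBr with Mg turnings)
Product: 14 ((2R,3S,4R)-4-(4-benzyloxy-3-methoxybenzyl)-2-aryl-3-[(TBDPSO)methyl]THF-4-ol)
Conditions: 2 + Mg, THF → ArMgBr; CuI (10 mol %), −20 → 0 °C, then 13
Reagents that add atoms: 4-benzyloxy-3-methoxyphenylmagnesium bromide, COc1cc([Mg]Br)ccc1OCc1ccccc1 (delivers aryl)
Why: Cu-catalysed SN2 opening of the epoxide at the unhindered CH2 gives the tertiary alcohol. The C4–O bond is not broken, so C4 keeps the configuration set in Step 10.

**Step 12**
Reactants: 14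
Product: 15 (bis-O-benzyl target, (2R,3S,4R))
Conditions: TBAF, THF, 0 °C → rt
Reagents that add atoms: none
Why: Fluoride desilylation; there is no carbonyl left, so no retro-aldol is possible.

**Step 13**
Reactants: 15
Product: 16 (target)
Conditions: H2 (1 atm), 10 % Pd/C, EtOAc/EtOH, rt, short reaction time
Reagents that add atoms: none
Why: Hydrogenolysis removes both aryl benzyl ethers. The 2-aryl-THF C–O bond and the tertiary alcohol survive under these mild conditions, and no stereocentre is affected.

## Compound list
1 | 4-bromo-2-methoxyphenol | COc1cc(Br)ccc1O | starting material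
2 | 1-(benzyloxy)-4-bromo-2-methoxybenzene | COc1cc(Br)ccc1OCc1ccccc1 | intermediate
3 | 4-(benzyloxy)-3-methoxybenzaldehyde | COc1cc(C=O)ccc1OCc1ccccc1 | starting material
4 | (4-benzyloxy-3-methoxyphenyl)methanol | COc1cc(CO)ccc1OCc1ccccc1 | intermediate
5 | ethyl 4-chloro-3-oxobutanoate | CCOC(=O)CC(=O)CCl | starting material
6 | ethyl 4-[(4-benzyloxy-3-methoxybenzyl)oxy]-3-oxobutanoate | CCOC(=O)CC(=O)COCc1ccc(OCc2ccccc2)c(OC)c1 | intermediate
7 | diazo ketoester | CCOC(=O)C(=[N+]=[N-])C(=O)COCc1ccc(OCc2ccccc2)c(OC)c1 | intermediate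
8 | ethyl (2R,3S)-2-aryl-4-oxotetrahydrofuran-3-carboxylate | O=C2CO[C@@H](c3ccc(OCc4ccccc4)c(OC)c3)[C@@H]2C(=O)OCC | intermediate
9 | [(2R,3R)-2-aryl-4-hydroxy-THF-3-yl]methanol (C4 epimers) | OC2CO[C@@H](c3ccc(OCc4ccccc4)c(OC)c3)[C@@H]2CO | intermediate
10 | primary TBDPS ether of 9 | OC2CO[C@@H](c3ccc(OCc4ccccc4)c(OC)c3)[C@@H]2CO[Si](c5ccccc5)(c5ccccc5)C(C)(C)C | intermediate
11 | (2R,3S)-2-aryl-3-[(TBDPSO)methyl]THF-4-one | O=C2CO[C@@H](c3ccc(OCc4ccccc4)c(OC)c3)[C@@H]2CO[Si](c5ccccc5)(c5ccccc5)C(C)(C)C | intermediate
12 | (2R,3S)-4-methylene-THF | C=C2CO[C@@H](c3ccc(OCc4ccccc4)c(OC)c3)[C@@H]2CO[Si](c5ccccc5)(c5ccccc5)C(C)(C)C | intermediate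
13 | spiro-epoxide (3S,6R,7S) | C1O[C@]12CO[C@@H](c3ccc(OCc4ccccc4)c(OC)c3)[C@@H]2CO[Si](c5ccccc5)(c5ccccc5)C(C)(C)C | intermediate
14 | (2R,3S,4R) tertiary alcohol, silyl- and benzyl-protected | COc1cc(C[C@]2(O)CO[C@@H](c3ccc(OCc4ccccc4)c(OC)c3)[C@@H]2CO[Si](c5ccccc5)(c5ccccc5)C(C)(C)C)ccc1OCc1ccccc1 | intermediate
15 | bis-O-benzyl target | COc1cc(C[C@]2(O)CO[C@@H](c3ccc(OCc4ccccc4)c(OC)c3)[C@@H]2CO)ccc1OCc1ccccc1 | intermediate
16 | (2R,3S,4R)-2-(4-hydroxy-3-methoxyphenyl)-4-(4-hydroxy-3-methoxybenzyl)-3-(hydroxymethyl)tetrahydrofuran-4-ol | COc1cc(C[C@]2(O)CO[C@@H](c3ccc(O)c(OC)c3)[C@@H]2CO)ccc1O | target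

## Totals and risks
Total steps: 13, including the aryl-bromide branch in Step 1. Longest linear sequence: 12 steps (Steps 2–13, from 3).

Three steps most likely to fail:
1. **Step 5 (Rh C–H insertion).** The risks are modest ee, wrong enantiomer, or Buchner/arene addition. Fallback: run the insertion with achiral Rh2(OAc)4 to give racemic material. Then resolve the diol 9 (or its primary acetate) enzymatically with a lipase and carry on.
2. **Step 10 (face selectivity of the epoxidation).** The 1,3-aryl group at C2 opposes the adjacent silyl arm, so the dr may be poor. Fallback (different approach): build C4 through a 5-aryl-γ-butyrolactone with an α-benzyl substituent. Hydroxylate its enolate with a Davis oxaziridine anti to the C3 substituent, then reduce the lactone and cyclodehydrate, which allows the benzylic C2 to equilibrate.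
3. **Step 11 (Grignard/Cu epoxide opening).** Meinwald rearrangement of the tertiary spiro-epoxide competes. Fallback (different approach): olefinate ketone 11 with ArCH2PPh3Cl to give the benzylidene. Then epoxidise it with DMDO anti to the C3 arm and open the epoxide by Pd/C hydrogenolysis at the benzylic carbon, which also removes the benzyl ethers.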